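**Assumptions**
- The SMILES is taken as definitive: the acyl-bearing carbon is flanked by CH2 and CHPh, Ph and prenyl are cis, acyl and Ph are trans. This is not the isomer favoured by an ocimene + chalcone Diels–Alder reaction, so a stepwise annulation is used instead.
- The antipode of the amine–thiourea catalyst in step 1 is whichever one delivers (1R,2S)-3; both antipodes are accessible, and the sense of induction is assumed, not derived.

**Retrosynthetic overview**
1. Ar–C(=O) bond last: target 13 ⇐ tris-MOM ketone 12 ⇐ Weinreb amide 8 + lithiated 1,3,5-tris(methoxymethoxy)benzene 11.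
2. C1 configuration (acyl trans to Ph) is thermodynamic: Krapcho dealkoxycarbonylation and equilibration of gem-diester 5.
3. The only ring formed is the cyclohexene, by Schweizer annulation of keto-malonate 3 with vinyltriphenylphosphonium bromide (Michael addition, then intramolecular Wittig).
4. Both permanent stereocentres come from one enamine-catalysed anti Michael addition of 6-methylhept-5-en-2-one to dimethyl benzylidenemalonate (acyclic anti = ring cis Ph/prenyl).
5. Ring order: both benzene rings are purchased; the cyclohexene is closed in step 2.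

**Step 1**
Reactants: 1, 6-methylhept-5-en-2-one; 2, dimethyl 2-benzylidenepropanedioate
Product: 3, dimethyl 2-[(1R,2S)-2-acetyl-5-methyl-1-phenylhex-4-en-1-yl]propanedioate (prenyl and Ph anti in the zigzag chain)
Conditions: 1 (5 equiv), Jacobsen-type primary amine–thiourea from trans-cyclohexane-1,2-diamine and a tert-leucine amide (15 mol%), PhCO2H (15 mol%), toluene, rt, 3–5 d; chromatography to remove the minor syn and CH3-attack isomers
Reagents that add atoms: none beyond reactants 1 and 2
Why: Asymmetric enamine Michael addition in which the primary amine forms the more substituted (Z)-enamine and the thiourea holds the malonate, so the internal α-carbon adds anti, setting C1′ (R, Ph) and C2′ (S, prenyl) together; the α-branched product does not readily re-form an enamine, so it is not epimerised.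

**Step 2**
Reactants: 3; 4, vinyltriphenylphosphonium bromide
Product: 5, dimethyl (5S,6S)-4-methyl-5-(3-methylbut-2-en-1-yl)-6-phenylcyclohex-3-ene-1,1-dicarboxylate
Conditions: NaH (1.05 equiv), THF, 0 °C; then 4, rt → reflux
Reagents that add atoms: vinyltriphenylphosphonium bromide, C=C[P+](c1ccccc1)(c1ccccc1)c1ccccc1.[Br-] (supplies the ring CH2–CH= unit)
Why: Schweizer annulation, in which only the malonate C–H (pKa about 16, versus about 26 for the ketone) is deprotonated, the anion adds to the vinylphosphonium salt, and the resulting ylide closes onto the methyl ketone by intramolecular Wittig to give the trisubstituted ring alkene; no stereocentre is touched (the descriptor at C6 changes only through CIP priorities).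

**Step 3**
Reactants: 5
Product: 6, methyl (1R,5S,6R)-4-methyl-5-(3-methylbut-2-en-1-yl)-6-phenylcyclohex-3-ene-1-carboxylate (ester trans to Ph)
Conditions: LiCl, H2O, DMSO, 150 °C; then NaOMe (cat.), MeOH, rt
Reagents that add atoms: none
Why: Krapcho dealkoxycarbonylation followed by enolate equilibration sets C1 as the thermodynamic epimer, with the ester equatorial and trans to the equatorial Ph while the allylic prenyl sits pseudo-axial to avoid A(1,2) strain with the vinyl methyl.

**Step 4**
Reactants: 6; 7, N,O-dimethylhydroxylamine hydrochloride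
Product: 8, (1R,5S,6R)-N-methoxy-N,4-dimethyl-5-(3-methylbut-2-en-1-yl)-6-phenylcyclohex-3-ene-1-carboxamide
Conditions: MeNH(OMe)·HCl, i-PrMgCl, THF, −20 → 0 °C
Reagents that add atoms: N,O-dimethylhydroxylamine hydrochloride, CNOC.Cl
Why: Direct ester-to-Weinreb-amide aminolysis with the magnesium amide; the alkenes are inert and C1 stays in its thermodynamic trans configuration.

**Step 5**
Reactants: 9, phloroglucinol; 10, chloromethyl methyl ether
Product: 11, 1,3,5-tris(methoxymethoxy)benzene
Conditions: NaH, DMF, 0 °C → rt; MOMCl (3.3 equiv)
Reagents that add atoms: MOMCl, COCCl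
Why: Williamson-type O-alkylation gives MOM ethers that both protect the phenols and direct the later ortho-lithiation.

**Step 6**
Reactants: 8; 11
Product: 12, [(1R,5S,6R)-4-methyl-5-(3-methylbut-2-en-1-yl)-6-phenylcyclohex-3-en-1-yl][2,4,6-tris(methoxymethoxy)phenyl]methanone
Conditions: 11, n-BuLi, THF, 0 °C, 1 h; then 8, −78 °C → rt
Reagents that add atoms: none beyond reactant 11 (aryl group)
Why: Directed ortho-lithiation between two MOM ethers followed by Weinreb ketone synthesis, where the chelated tetrahedral intermediate and the hindered di-ortho-substituted ketone prevent over-addition; no stereocentre is formed and C1 remains the favoured trans epimer.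

**Step 7**
Reactants: 12
Product: 13, (2,4,6-trihydroxyphenyl)[(1R,5S,6R)-4-methyl-5-(3-methylbut-2-en-1-yl)-6-phenylcyclohex-3-en-1-yl]methanone (target)
Conditions: 3 M aq. HCl, MeOH, 40 °C
Reagents that add atoms: none
Why: Acid-catalysed acetal (MOM) hydrolysis under conditions routinely tolerated by prenyl groups; C1 is already the thermodynamic epimer, so any acid-mediated enolisation cannot scramble it.

**Compound list**
1 | 6-methylhept-5-en-2-one | CC(=O)CCC=C(C)C | starting material
2 | dimethyl 2-benzylidenepropanedioate | COC(=O)C(=Cc1ccccc1)C(=O)OC | starting material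
3 | dimethyl 2-[(1R,2S)-2-acetyl-5-methyl-1-phenylhex-4-en-1-yl]propanedioate | CC(C)=CC[C@@H]([C@@H](c1ccccc1)C(C(=O)OC)C(=O)OC)C(C)=O | intermediate
4 | vinyltriphenylphosphonium bromide | C=C[P+](c1ccccc1)(c1ccccc1)c1ccccc1.[Br-] | starting material
5 | dimethyl (5S,6S)-4-methyl-5-(3-methylbut-2-en-1-yl)-6-phenylcyclohex-3-ene-1,1-dicarboxylate | CC(C)=CC[C@@H]1C(C)=CCC(C(=O)OC)(C(=O)OC)[C@@H]1c1ccccc1 | intermediate
6 | methyl (1R,5S,6R)-4-methyl-5-(3-methylbut-2-en-1-yl)-6-phenylcyclohex-3-ene-1-carboxylate | CC(C)=CC[C@@H]1C(C)=CC[C@@H](C(=O)OC)[C@@H]1c1ccccc1 | intermediate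
7 | N,O-dimethylhydroxylamine hydrochloride | CNOC.Cl | starting material
8 | (1R,5S,6R)-N-methoxy-N,4-dimethyl-5-(3-methylbut-2-en-1-yl)-6-phenylcyclohex-3-ene-1-carboxamide | CC(C)=CC[C@@H]1C(C)=CC[C@@H](C(=O)N(C)OC)[C@@H]1c1ccccc1 | intermediate
9 | phloroglucinol (benzene-1,3,5-triol) | Oc1cc(O)cc(O)c1 | starting material
10 | chloromethyl methyl ether (MOMCl) | COCCl | starting material
11 | 1,3,5-tris(methoxymethoxy)benzene | COCOc1cc(OCOC)cc(OCOC)c1 | intermediate
12 | [(1R,5S,6R)-4-methyl-5-(3-methylbut-2-en-1-yl)-6-phenylcyclohex-3-en-1-yl][2,4,6-tris(methoxymethoxy)phenyl]methanone | CC(C)=CC[C@@H]1C(C)=CC[C@@H](C(=O)c2c(OCOC)cc(OCOC)cc2OCOC)[C@@H]1c1ccccc1 | intermediate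
13 | (2,4,6-trihydroxyphenyl)[(1R,5S,6R)-4-methyl-5-(3-methylbut-2-en-1-yl)-6-phenylcyclohex-3-en-1-yl]methanone | CC(C)=CC[C@@H]1C(C)=CC[C@@H](C(=O)c2c(O)cc(O)cc2O)[C@@H]1c1ccccc1 | target

**Totals**
Total steps: 7. Longest linear sequence: 6 (1 → 3 → 5 → 6 → 8 → 12 → 13).

**Three steps most likely to fail, with fallbacks**
1. Step 1 (benzylidene malonate is a weak acceptor for enamines; regioselectivity for the internal CH2 over CH3, anti selectivity and ee are all required at once). Fallback: make the regiodefined (Z)-silyl enol ether by CuBr·SMe2/TMSCl-mediated conjugate addition of 2-methylprop-1-enylmagnesium bromide to methyl vinyl ketone, then add it to 2 in a Cu(II)–bis(oxazoline)-catalysed Mukaiyama–Michael reaction (Lewis-acid activation, no regiochemical ambiguity).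
2. Step 2 (a hindered tertiary malonate must add to the vinylphosphonium salt, and the basic ylide could epimerise the ketone α-centre before it cyclises). Fallback: ring-closing metathesis route to the same 5: C-allylate the malonate of 3 (allyl bromide, K2CO3), methylenate the ketone under non-basic conditions (Zn/CH2Br2/TiCl4), and close the ring with Grubbs II.
3. Step 6 (two hindered partners; the aryllithium may deprotonate C1 instead of adding). Fallback: reduce ester 6 to the aldehyde (DIBAL-H, −78 °C), add lithiated 11 to give the carbinol, and oxidise with Dess–Martin periodinane to 12.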